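**One-step world.** In a one-step world a catalyst turns over at a steady rate, so my question for the next run is whether the rate read from the beta run justifies charging more free catalyst.

| setting | beta | flask |
|---|---|---|
| solid substrate | 0.020 M | 0.020 M |
| second substrate | 10 mM | 10.0 mM |
| free catalyst | 0.40 mM | 0.40 mM |
| remark | the very flask that is asked about, followed so far |  |
| time |  | 1.5 h |

- beta (time / min: target / %): 2.50: 2.7; 8.00: 3.3; 12.0: 3.3; 20.0: 5.2; 30.0: 11.8; 40.0: 13.5

(scatter of a reading: 1 percentage point)

1. amount of target at 1.5 h, in percent of the solid substrate charged
2. the change that raises the amount of target at 1.5 h, in percent of the solid substrate charged most ("none" if none brings more than 2 percentage points) (north / south-east / west / none)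
3. amount of target at 1.5 h, in percent of the solid substrate charged, after north

- north: doubling the amount of free catalyst, all else as stated
- south-east: doubling the dissolution coefficient of the solid substrate, all else as stated
- west: doubling the solubility of the solid substrate, all else as stated

**First answer.** Beta is this very flask, and its last reading, 13.5% at 40.0 min, reads as 0.169 /min; I carry this turnover rate, the target made per charged free catalyst per minute, a mean with the scatter of that reading. Held steady to 1.5 h, it gives 30.4%.

**Going round.** I assume that each target uses one second substrate and that the rate follows the mean second substrate left, which is its charge minus half of what is used. Putting the answer back gives 21.1%, and further rounds settle at 23.3%.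

**Next run.** Twice the free catalyst doubles the turnover in this picture and settles at 37.8%. I choose north on this picture as a judgement, since beta, at 0.40 mM, varied neither free catalyst nor dissolving nor solubility, so no reading ranks the changes.

**The flask.** The forecast says 27%, north and 38%, holding that “catalyst turnover probably limits the rate”, and its first figure stands above my 23.3%.

The flask gives 19.9%, and north gives 34.9%, so my choice holds, while the turnover rate over 1.5 h comes to 0.110 /min, less than the reading. starting material + free catalyst ⇌ catalyst intermediate A (K = 140 /M, k = 1.20 /M/s); 2 starting material → homo dimer (k = 0.0464 /M/s); second substrate + free catalyst ⇌ catalyst intermediate B (K = 260 /M, k = 1.33 /M/s); solid substrate ⇌ starting material, rate k4*(cs4 - [starting material]) while solid is left; crystals form when [starting material] > cs4 (solubility = 9.30 mM, k = 0.00900 /s); catalyst intermediate B → free catalyst + second product (k = 0.0509 /s); second substrate ⇌ dormant form (K = 1.80, k = 6.57 × 10⁻⁴ /s); catalyst intermediate A → free catalyst + target (k = 0.00834 /s)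

At 0.150 h, c(starting material) is lost to homo dimer at 0.394 mM/min, faster than target forms at 0.0681 mM/min.

**More solid.** In the neighbour flask with 0.050 M of solid substrate, all else as in the recipe, the turnover rate gives 12.2% of that charge and the rounds settle at 9.32%; the computed result is 12.6%.

(All runs were computed with made-up constants; the scatter is artificial.)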